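**Strategy**

The target is cut at C11=C12 (ring-closing metathesis) and, decisively, at C9–C10 and C12–C13. The ring segment C13–O7–C7–C8–C9 is treated as a 2-ethyl-1,3-dioxane in which C13 is the acetal carbon and C9 carries an ionisable acetate. In one flask a (Z)-γ-silyloxyallylstannane adds to the dioxanyl cation at C9 and trivinylaluminium then opens the acetal at C13 with retention, so the temporary ring relays the malate-derived C7 centre to C9 and C13 while both C–C bonds form. Metathesis closes the oxocene; aldehyde propargylation, diyne semireduction and invertive chlorination complete the side chain.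

Key step: step 7

Remark: atoms are numbered along the chain from the alkyne terminus (C1) to the ethyl CH3 (C15), O7 being the ring oxygen between C7 and C13; the five starting materials 1, 5, 10, 20 and 22 are taken to be purchasable.

**Route**

Step 1
Reactants: 1 dimethyl (R)-malate
Product: 2 methyl (3R)-3,4-dihydroxybutanoate
Conditions: BH3·SMe2, NaBH4 (5 mol %), THF, 0 °C → rt; then MeOH
Reagents that add atoms: none
Why: Hydroxyl-directed borane reduction, in which the alkoxyborane formed at the carbinol delivers hydride to the adjacent ester through a five-membered chelate, should reduce only the α-hydroxy ester and leave the stereocentre (future C7) untouched.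

Step 2
Reactants: 2 methyl (3R)-3,4-dihydroxybutanoate
Product: 3 methyl (3R)-4-[(tert-butyldiphenylsilyl)oxy]-3-hydroxybutanoate
Conditions: t-BuPh2SiCl, imidazole, CH2Cl2, 0 °C
Reagents that add atoms: tert-butyl(chloro)diphenylsilane, CC(C)(C)[Si](Cl)(c1ccccc1)c1ccccc1
Why: Chemoselective silylation should occur at the primary hydroxyl because the bulky silyl chloride discriminates strongly against the secondary one.

Step 3
Reactants: 3 methyl (3R)-4-[(tert-butyldiphenylsilyl)oxy]-3-hydroxybutanoate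
Product: 4 (3R)-4-[(tert-butyldiphenylsilyl)oxy]-3-hydroxybutanoic acid
Conditions: LiOH, THF–H2O, 0 °C; then aq. HCl to pH 3
Reagents that add atoms: lithium hydroxide, [Li+].[OH-]
Why: Ester saponification under mild conditions should leave the silyl ether and the stereocentre intact.

Step 4
Reactants: 4 (3R)-4-[(tert-butyldiphenylsilyl)oxy]-3-hydroxybutanoic acid; 5 propanal
Product: 7 (2S,6R)-6-{[(tert-butyldiphenylsilyl)oxy]methyl}-2-ethyl-1,3-dioxan-4-one (2,6-cis), via bis(trimethylsilyl) derivative 6 (not isolated)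
Conditions: (Me3Si)2NH, CH2Cl2, rt; then 5, Me3SiOTf (5 mol %), CH2Cl2, −78 °C
Reagents that add atoms: none
Why: Silyl-triflate-catalysed acetalisation of the bis-silylated β-hydroxy acid by the aldehyde (silyl-mediated dioxanone formation) should set the new acetal carbon C13 cis to the C7 substituent, because both groups sit equatorially in the chair.

Step 5
Reactants: 7 (2S,6R)-6-{[(tert-butyldiphenylsilyl)oxy]methyl}-2-ethyl-1,3-dioxan-4-one
Product: 9 (2S,6R)-6-{[(tert-butyldiphenylsilyl)oxy]methyl}-2-ethyl-1,3-dioxan-4-yl acetate (C4 epimers), via aluminium lactol alkoxide 8 (not isolated)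
Conditions: i-Bu2AlH, CH2Cl2, −78 °C; then pyridine, DMAP, Ac2O, −78 → −20 °C
Reagents that add atoms: acetic anhydride, CC(=O)OC(C)=O
Why: Reductive acetylation of the lactone should trap the tetrahedral aluminium hemiacetal by O-acylation before it collapses; the configuration at the acetate carbon (C9) does not matter because it is ionised in step 7.

Step 6
Reactants: 10 allyloxy(tert-butyl)dimethylsilane
Product: 12 tributyl[(2Z)-3-{[tert-butyl(dimethyl)silyl]oxy}prop-2-en-1-yl]stannane, via lithiated allyl ether 11 (not isolated)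
Conditions: s-BuLi, THF, −78 °C; then Bu3SnCl, −78 °C
Reagents that add atoms: tributyltin chloride, CCCC[Sn](Cl)(CCCC)CCCC
Why: Kinetic allylic deprotonation should give the internally coordinated (Z)-alkoxyallyllithium, which is stannylated at the carbon remote from oxygen to give the (Z)-γ-silyloxyallylstannane.

Step 7
Reactants: 9 (2S,6R)-6-{[(tert-butyldiphenylsilyl)oxy]methyl}-2-ethyl-1,3-dioxan-4-yl acetate; 12 tributyl[(2Z)-3-{[tert-butyl(dimethyl)silyl]oxy}prop-2-en-1-yl]stannane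
Product: 14 (3R,4R,6R)-3-{[tert-butyl(dimethyl)silyl]oxy}-7-[(tert-butyldiphenylsilyl)oxy]-6-[(3R)-pent-1-en-3-yloxy]hept-1-en-4-ol, via dioxane adduct 13 (not isolated)
Conditions: Me3SiOTf (1.1 equiv), CH2Cl2, −78 °C; then (CH2=CH)3Al (from CH2=CHMgBr and AlCl3), toluene, −78 → 0 °C; aq. KNaC4H4O6 (Rochelle salt)
Reagents that add atoms: trivinylaluminium, C=C[Al](C=C)C=C
Why: Proposed new method: Me3SiOTf ionises the anomeric acetate of 9 to a 1,3-dioxan-4-yl oxocarbenium ion that stannane 12 captures by anti-SE2′ attack through its oxygen-bearing carbon (C10) to give dioxane 13, after which trivinylaluminium coordinates O9, ionises C13–O9 to a contact ion pair and delivers a vinyl group from aluminium to the same face of C13. The closest known reaction types are the Lewis-acid-mediated axial addition of allyl metals to 4-acetoxy-1,3-dioxanes and the retentive alkylative opening of 1,3-dioxane acetals by organoaluminium reagents; their union in one flask and the alkenyl transfer are untested. No ring is closed: the 1,3-dioxane is a temporary ring that is opened in the second event. C9 is set by stereoelectronically controlled axial attack on the half-chair cation anti to the equatorial C7 substituent (4,6-trans), C10 by the open transition state of the (Z)-γ-silyloxyallylstannane (syn to C9–O), and C13 by retention of the 2,6-cis acetal configuration fixed in step 4. The step needs chemoselectivity (acetate ionisation before acetal opening, secured by running the first event at −78 °C and adding the alane only afterwards) and regioselectivity for C13–O9 over C13–O7 cleavage, secured by the axial C9 branch, which makes O9 the oxygen whose departure relieves syn-axial strain, as in pentane-2,4-diol acetals.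

Step 8
Reactants: 14 (3R,4R,6R)-3-{[tert-butyl(dimethyl)silyl]oxy}-7-[(tert-butyldiphenylsilyl)oxy]-6-[(3R)-pent-1-en-3-yloxy]hept-1-en-4-ol
Product: 15 (2R,5R,6R,8R)-5-{[tert-butyl(dimethyl)silyl]oxy}-8-{[(tert-butyldiphenylsilyl)oxy]methyl}-2-ethyl-5,6,7,8-tetrahydro-2H-oxocin-6-ol
Conditions: second-generation Grubbs catalyst RuCl2(=CHPh)(PCy3)(H2IMes) (5 mol %), CH2Cl2 (2 mM), 40 °C
Reagents that add atoms: none
Why: Ring-closing metathesis of the two terminal alkenes should be helped by the gauche C9–O/C10–O arrangement, and the eight-membered ring can only hold the Z alkene.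

Step 9
Reactants: 15 (2R,5R,6R,8R)-5-{[tert-butyl(dimethyl)silyl]oxy}-8-{[(tert-butyldiphenylsilyl)oxy]methyl}-2-ethyl-5,6,7,8-tetrahydro-2H-oxocin-6-ol
Product: 16 (2R,5R,6R,8R)-8-{[(tert-butyldiphenylsilyl)oxy]methyl}-2-ethyl-5,6,7,8-tetrahydro-2H-oxocine-5,6-diol
Conditions: HF·pyridine, pyridine, THF, 0 °C
Reagents that add atoms: none
Why: Buffered fluoride should cleave the secondary tert-butyldimethylsilyl ether, which is far more labile than the primary tert-butyldiphenylsilyl ether.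

Step 10
Reactants: 16 (2R,5R,6R,8R)-8-{[(tert-butyldiphenylsilyl)oxy]methyl}-2-ethyl-5,6,7,8-tetrahydro-2H-oxocine-5,6-diol
Product: 17 (2R,5R,6R,8R)-8-{[(tert-butyldiphenylsilyl)oxy]methyl}-2-ethyl-5,6,7,8-tetrahydro-2H-oxocine-5,6-diyl diacetate
Conditions: Ac2O, pyridine, DMAP (cat.), CH2Cl2, rt
Reagents that add atoms: acetic anhydride, CC(=O)OC(C)=O
Why: Nucleophile-catalysed acylation should acetylate both secondary alcohols without touching any stereocentre.

Step 11
Reactants: 17 (2R,5R,6R,8R)-8-{[(tert-butyldiphenylsilyl)oxy]methyl}-2-ethyl-5,6,7,8-tetrahydro-2H-oxocine-5,6-diyl diacetate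
Product: 18 (2R,5R,6R,8R)-2-ethyl-8-(hydroxymethyl)-5,6,7,8-tetrahydro-2H-oxocine-5,6-diyl diacetate
Conditions: Bu4NF, AcOH, THF, 0 °C → rt
Reagents that add atoms: none
Why: Acetic-acid-buffered fluoride should remove the remaining silyl ether without acetate cleavage or migration.

Step 12
Reactants: 18 (2R,5R,6R,8R)-2-ethyl-8-(hydroxymethyl)-5,6,7,8-tetrahydro-2H-oxocine-5,6-diyl diacetate
Product: 19 (2R,5R,6R,8R)-2-ethyl-8-formyl-5,6,7,8-tetrahydro-2H-oxocine-5,6-diyl diacetate
Conditions: Dess–Martin periodinane, NaHCO3, CH2Cl2, 0 °C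
Reagents that add atoms: none
Why: Dess–Martin oxidation under buffered conditions should give the α-alkoxy aldehyde without epimerising C7.

Step 13
Reactants: 19 (2R,5R,6R,8R)-2-ethyl-8-formyl-5,6,7,8-tetrahydro-2H-oxocine-5,6-diyl diacetate; 20 allenylboronic acid pinacol ester
Product: 21 (2R,5R,6R,8R)-2-ethyl-8-[(1S)-1-hydroxybut-3-yn-1-yl]-5,6,7,8-tetrahydro-2H-oxocine-5,6-diyl diacetate
Conditions: 20, (PhO)2P(O)OH (10 mol %), toluene, −20 °C → rt; aq. NaHCO3
Reagents that add atoms: none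
Why: Brønsted-acid-accelerated allenylboration through a closed six-membered SE2′ transition state should give the homopropargylic alcohol, with C6 set by Felkin–Anh attack anti to the ring C7–O bond (O6/O7 erythro, 6S).

Step 14
Reactants: 21 (2R,5R,6R,8R)-2-ethyl-8-[(1S)-1-hydroxybut-3-yn-1-yl]-5,6,7,8-tetrahydro-2H-oxocine-5,6-diyl diacetate; 22 (bromoethynyl)tri(propan-2-yl)silane
Product: 23 (2R,5R,6R,8R)-2-ethyl-8-[(1S)-1-hydroxy-6-(triisopropylsilyl)hexa-3,5-diyn-1-yl]-5,6,7,8-tetrahydro-2H-oxocine-5,6-diyl diacetate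
Conditions: 22, PdCl2(PPh3)2 (3 mol %), CuI (6 mol %), i-Pr2NH, THF, 0 °C → rt
Reagents that add atoms: none
Why: Palladium/copper-catalysed alkynyl–alkynyl cross-coupling (Cadiot–Chodkiewicz-type) should join the terminal alkyne to the bromoalkyne under a hindered amine that spares the acetates.

Step 15
Reactants: 23 (2R,5R,6R,8R)-2-ethyl-8-[(1S)-1-hydroxy-6-(triisopropylsilyl)hexa-3,5-diyn-1-yl]-5,6,7,8-tetrahydro-2H-oxocine-5,6-diyl diacetate
Product: 24 (2R,5R,6R,8R)-2-ethyl-8-[(1S,3Z)-1-hydroxy-6-(triisopropylsilyl)hex-3-en-5-yn-1-yl]-5,6,7,8-tetrahydro-2H-oxocine-5,6-diyl diacetate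
Conditions: Zn [activated by Cu(OAc)2 and AgNO3], MeOH–H2O (1:1), rt
Reagents that add atoms: none
Why: Activated zinc should deliver two hydrogens cis to the conjugated triple bond that is not silylated (Z-selective semireduction of a 1,3-diyne), leaving the hindered silylalkyne and the isolated ring alkene untouched.

Step 16
Reactants: 24 (2R,5R,6R,8R)-2-ethyl-8-[(1S,3Z)-1-hydroxy-6-(triisopropylsilyl)hex-3-en-5-yn-1-yl]-5,6,7,8-tetrahydro-2H-oxocine-5,6-diyl diacetate
Product: 25 (2R,5R,6R,8R)-8-[(1R,3Z)-1-chloro-6-(triisopropylsilyl)hex-3-en-5-yn-1-yl]-2-ethyl-5,6,7,8-tetrahydro-2H-oxocine-5,6-diyl diacetate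
Conditions: CCl4, (n-C8H17)3P, toluene, 70 °C
Reagents that add atoms: carbon tetrachloride, ClC(Cl)(Cl)Cl
Why: In this Appel reaction chloride should displace the alkoxyphosphonium ion by SN2 with inversion, converting the (6S) alcohol into the (6R) chloride.

Step 17
Reactants: 25 (2R,5R,6R,8R)-8-[(1R,3Z)-1-chloro-6-(triisopropylsilyl)hex-3-en-5-yn-1-yl]-2-ethyl-5,6,7,8-tetrahydro-2H-oxocine-5,6-diyl diacetate
Product: 26 (2R,5R,6R,8R)-8-[(1R,3Z)-1-chlorohex-3-en-5-yn-1-yl]-2-ethyl-5,6,7,8-tetrahydro-2H-oxocine-5,6-diyl diacetate (CNP0268129.3)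
Conditions: Bu4NF, THF, −20 → 0 °C; aq. NH4Cl
Reagents that add atoms: none
Why: Fluoride-induced protodesilylation of the alkynylsilane at low temperature should free the terminal alkyne without disturbing the acetates or the chloride.

**Compound list**

1 | dimethyl (R)-malate | COC(=O)C[C@@H](O)C(=O)OC | starting material
2 | methyl (3R)-3,4-dihydroxybutanoate | COC(=O)C[C@@H](O)CO | intermediate
3 | methyl (3R)-4-[(tert-butyldiphenylsilyl)oxy]-3-hydroxybutanoate | COC(=O)C[C@@H](O)CO[Si](c1ccccc1)(c1ccccc1)C(C)(C)C | intermediate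
4 | (3R)-4-[(tert-butyldiphenylsilyl)oxy]-3-hydroxybutanoic acid | OC(=O)C[C@@H](O)CO[Si](c1ccccc1)(c1ccccc1)C(C)(C)C | intermediate
5 | propanal | CCC=O | starting material
6 | trimethylsilyl (3R)-4-[(tert-butyldiphenylsilyl)oxy]-3-[(trimethylsilyl)oxy]butanoate | C[Si](C)(C)OC(=O)C[C@@H](O[Si](C)(C)C)CO[Si](c1ccccc1)(c1ccccc1)C(C)(C)C | intermediate
7 | (2S,6R)-6-{[(tert-butyldiphenylsilyl)oxy]methyl}-2-ethyl-1,3-dioxan-4-one (2,6-cis) | CC[C@H]1O[C@@H](CO[Si](c2ccccc2)(c2ccccc2)C(C)(C)C)CC(=O)O1 | intermediate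
8 | diisobutylaluminium alkoxide of (2S,6R)-6-{[(tert-butyldiphenylsilyl)oxy]methyl}-2-ethyl-1,3-dioxan-4-ol | CC[C@H]1O[C@@H](CO[Si](c2ccccc2)(c2ccccc2)C(C)(C)C)CC(O[Al](CC(C)C)CC(C)C)O1 | intermediate
9 | (2S,6R)-6-{[(tert-butyldiphenylsilyl)oxy]methyl}-2-ethyl-1,3-dioxan-4-yl acetate (C4 epimers) | CC[C@H]1O[C@@H](CO[Si](c2ccccc2)(c2ccccc2)C(C)(C)C)CC(OC(C)=O)O1 | intermediate
10 | allyloxy(tert-butyl)dimethylsilane | C=CCO[Si](C)(C)C(C)(C)C | starting material
11 | [(2Z)-3-{[tert-butyl(dimethyl)silyl]oxy}prop-2-en-1-yl]lithium | [Li]C/C=C\O[Si](C)(C)C(C)(C)C | intermediate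
12 | tributyl[(2Z)-3-{[tert-butyl(dimethyl)silyl]oxy}prop-2-en-1-yl]stannane | CCCC[Sn](CCCC)(CCCC)C/C=C\O[Si](C)(C)C(C)(C)C | intermediate
13 | (2S,4R,6R)-4-[(1R)-1-{[tert-butyl(dimethyl)silyl]oxy}prop-2-en-1-yl]-6-{[(tert-butyldiphenylsilyl)oxy]methyl}-2-ethyl-1,3-dioxane | CC[C@H]1O[C@@H](CO[Si](c2ccccc2)(c2ccccc2)C(C)(C)C)C[C@H]([C@H](O[Si](C)(C)C(C)(C)C)C=C)O1 | intermediate
14 | (3R,4R,6R)-3-{[tert-butyl(dimethyl)silyl]oxy}-7-[(tert-butyldiphenylsilyl)oxy]-6-[(3R)-pent-1-en-3-yloxy]hept-1-en-4-ol | CC(C)(C)[Si](c1ccccc1)(c1ccccc1)OC[C@H](O[C@H](CC)C=C)C[C@@H](O)[C@H](O[Si](C)(C)C(C)(C)C)C=C | intermediate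
15 | (2R,5R,6R,8R)-5-{[tert-butyl(dimethyl)silyl]oxy}-8-{[(tert-butyldiphenylsilyl)oxy]methyl}-2-ethyl-5,6,7,8-tetrahydro-2H-oxocin-6-ol | CC(C)(C)[Si](c1ccccc1)(c1ccccc1)OC[C@H]2C[C@@H](O)[C@H](O[Si](C)(C)C(C)(C)C)/C=C\[C@@H](CC)O2 | intermediate
16 | (2R,5R,6R,8R)-8-{[(tert-butyldiphenylsilyl)oxy]methyl}-2-ethyl-5,6,7,8-tetrahydro-2H-oxocine-5,6-diol | CC(C)(C)[Si](c1ccccc1)(c1ccccc1)OC[C@H]2C[C@@H](O)[C@H](O)/C=C\[C@@H](CC)O2 | intermediate
17 | (2R,5R,6R,8R)-8-{[(tert-butyldiphenylsilyl)oxy]methyl}-2-ethyl-5,6,7,8-tetrahydro-2H-oxocine-5,6-diyl diacetate | CC(C)(C)[Si](c1ccccc1)(c1ccccc1)OC[C@H]2C[C@@H](OC(C)=O)[C@H](OC(C)=O)/C=C\[C@@H](CC)O2 | intermediate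
18 | (2R,5R,6R,8R)-2-ethyl-8-(hydroxymethyl)-5,6,7,8-tetrahydro-2H-oxocine-5,6-diyl diacetate | OC[C@H]1C[C@@H](OC(C)=O)[C@H](OC(C)=O)/C=C\[C@@H](CC)O1 | intermediate
19 | (2R,5R,6R,8R)-2-ethyl-8-formyl-5,6,7,8-tetrahydro-2H-oxocine-5,6-diyl diacetate | O=C[C@H]1C[C@@H](OC(C)=O)[C@H](OC(C)=O)/C=C\[C@@H](CC)O1 | intermediate
20 | allenylboronic acid pinacol ester (4,4,5,5-tetramethyl-2-propa-1,2-dienyl-1,3,2-dioxaborolane) | C=C=CB1OC(C)(C)C(C)(C)O1 | starting material
21 | (2R,5R,6R,8R)-2-ethyl-8-[(1S)-1-hydroxybut-3-yn-1-yl]-5,6,7,8-tetrahydro-2H-oxocine-5,6-diyl diacetate | C#CC[C@H](O)[C@H]1C[C@@H](OC(C)=O)[C@H](OC(C)=O)/C=C\[C@@H](CC)O1 | intermediate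
22 | (bromoethynyl)tri(propan-2-yl)silane | CC(C)[Si](C#CBr)(C(C)C)C(C)C | starting material
23 | (2R,5R,6R,8R)-2-ethyl-8-[(1S)-1-hydroxy-6-(triisopropylsilyl)hexa-3,5-diyn-1-yl]-5,6,7,8-tetrahydro-2H-oxocine-5,6-diyl diacetate | CC(C)[Si](C#CC#CC[C@H](O)[C@H]1C[C@@H](OC(C)=O)[C@H](OC(C)=O)/C=C\[C@@H](CC)O1)(C(C)C)C(C)C | intermediate
24 | (2R,5R,6R,8R)-2-ethyl-8-[(1S,3Z)-1-hydroxy-6-(triisopropylsilyl)hex-3-en-5-yn-1-yl]-5,6,7,8-tetrahydro-2H-oxocine-5,6-diyl diacetate | CC(C)[Si](C#C/C=C\C[C@H](O)[C@H]1C[C@@H](OC(C)=O)[C@H](OC(C)=O)/C=C\[C@@H](CC)O1)(C(C)C)C(C)C | intermediate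
25 | (2R,5R,6R,8R)-8-[(1R,3Z)-1-chloro-6-(triisopropylsilyl)hex-3-en-5-yn-1-yl]-2-ethyl-5,6,7,8-tetrahydro-2H-oxocine-5,6-diyl diacetate | CC(C)[Si](C#C/C=C\C[C@@H](Cl)[C@H]1C[C@@H](OC(C)=O)[C@H](OC(C)=O)/C=C\[C@@H](CC)O1)(C(C)C)C(C)C | intermediate
26 | (2R,5R,6R,8R)-8-[(1R,3Z)-1-chlorohex-3-en-5-yn-1-yl]-2-ethyl-5,6,7,8-tetrahydro-2H-oxocine-5,6-diyl diacetate (CNP0268129.3) | C#C/C=C\C[C@@H](Cl)[C@H]1C[C@@H](OC(C)=O)[C@H](OC(C)=O)/C=C\[C@@H](CC)O1 | target

**Step count and risks**

Total step count: 17. Longest linear sequence: 16 steps (steps 1–5 and 7–17, from dimethyl (R)-malate); step 6 is a one-step side branch.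

Step 7 (proposed new method) is the step most likely to fail. The acetal may ionise at the wrong oxygen (C13–O7 instead of C13–O9), which after metathesis would lead to a six-membered ether. Vinyl transfer may also lose stereochemical fidelity at C13 if a free oxocarbenium ion intervenes. The acetal may open before the stannane has added, and the alane may be consumed by the silyl acetate formed in the first event. The fallback uses known chemistry, sets out from ester 3 and forms the two bonds in separate operations: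
- Iridium-catalysed branch-selective allylic etherification of the zinc alkoxide of 3 with methyl (E)-pent-2-enyl carbonate ([Ir(cod)Cl]2, chiral phosphoramidite, Et2Zn, THF) would give methyl (3R)-4-[(tert-butyldiphenylsilyl)oxy]-3-[(3R)-pent-1-en-3-yloxy]butanoate F1, with C13 set by the catalyst.
- Reduction with i-Bu2AlH at −78 °C would give (3R)-4-[(tert-butyldiphenylsilyl)oxy]-3-[(3R)-pent-1-en-3-yloxy]butanal F2.
- MgBr2·OEt2-mediated addition of stannane 12 under chelation control (six-membered chelate between the aldehyde and O7 for the 1,3-anti relation, open transition state for the syn diol) would come back to the route at 14.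

Step 15 may fail through over-reduction of the enyne or reduction of the silylated triple bond instead of the internal one. The fallback sets out from alkyne 21 and builds the Z alkene before the second alkyne is attached:
- Iodination (N-iodosuccinimide, AgNO3 cat., acetone) would give (2R,5R,6R,8R)-2-ethyl-8-[(1S)-1-hydroxy-4-iodobut-3-yn-1-yl]-5,6,7,8-tetrahydro-2H-oxocine-5,6-diyl diacetate F3.
- Diimide reduction (2-nitrobenzenesulfonylhydrazide, Et3N) would give the (Z)-vinyl iodide (2R,5R,6R,8R)-2-ethyl-8-[(1S,3Z)-1-hydroxy-4-iodobut-3-en-1-yl]-5,6,7,8-tetrahydro-2H-oxocine-5,6-diyl diacetate F4.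
- Sonogashira coupling with ethynyltri(propan-2-yl)silane (Pd(PPh3)4, CuI, i-Pr2NH) would come back to the route at 24.

Step 13 may fail through poor facial selectivity at the aldehyde (chelate-type attack competing with Felkin–Anh attack) or through epimerisation of the α-alkoxy aldehyde before addition. The fallback sets out from 21 obtained as a C6-epimer mixture and moves the stereocontrol to a ketone reduction:
- Dess–Martin oxidation would give ketone (2R,5R,6R,8R)-8-(but-3-ynoyl)-2-ethyl-5,6,7,8-tetrahydro-2H-oxocine-5,6-diyl diacetate F5.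
- Reduction with Zn(BH4)2 (Et2O, −30 °C), with zinc bridging the ketone oxygen and O7 and hydride arriving from the face of H7, should return the single (6S) alcohol and come back to the route at 21.

Further compounds
F1 | step 7 | methyl (3R)-4-[(tert-butyldiphenylsilyl)oxy]-3-[(3R)-pent-1-en-3-yloxy]butanoate | COC(=O)C[C@@H](O[C@H](CC)C=C)CO[Si](c1ccccc1)(c1ccccc1)C(C)(C)C
F2 | step 7 | (3R)-4-[(tert-butyldiphenylsilyl)oxy]-3-[(3R)-pent-1-en-3-yloxy]butanal | O=CC[C@@H](O[C@H](CC)C=C)CO[Si](c1ccccc1)(c1ccccc1)C(C)(C)C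
F3 | step 15 | (2R,5R,6R,8R)-2-ethyl-8-[(1S)-1-hydroxy-4-iodobut-3-yn-1-yl]-5,6,7,8-tetrahydro-2H-oxocine-5,6-diyl diacetate | IC#CC[C@H](O)[C@H]1C[C@@H](OC(C)=O)[C@H](OC(C)=O)/C=C\[C@@H](CC)O1
F4 | step 15 | (2R,5R,6R,8R)-2-ethyl-8-[(1S,3Z)-1-hydroxy-4-iodobut-3-en-1-yl]-5,6,7,8-tetrahydro-2H-oxocine-5,6-diyl diacetate | I/C=C\C[C@H](O)[C@H]1C[C@@H](OC(C)=O)[C@H](OC(C)=O)/C=C\[C@@H](CC)O1
F5 | step 13 | (2R,5R,6R,8R)-8-(but-3-ynoyl)-2-ethyl-5,6,7,8-tetrahydro-2H-oxocine-5,6-diyl diacetate | C#CCC(=O)[C@H]1C[C@@H](OC(C)=O)[C@H](OC(C)=O)/C=C\[C@@H](CC)O1
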